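**Retrosynthetic overview**

- The strategy rests on one feature: C4 of the 3,4-dihydro-2H-pyran ring is a bare CH2 between C3, which can carry a formyl acceptor at the future CH2OAc carbon, and C5, which carries the donor benzofuran-2-yl group. This is the 1,3-pattern of a donor–acceptor cyclopropane.
- The target is traced back, through desilylation, acetylation and aldehyde reduction, to a trans-2-aryl-5-benzofuranyl-dihydropyran-3-carbaldehyde. This aldehyde comes from a 3-oxabicyclo[3.1.0]hexane-1-carbaldehyde by cleavage of the fused C1–C5 bond, so the pyran ring appears by fragmentation.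
- The bicycle comes from hydroxyl-directed methylene transfer to the tetrasubstituted C3=C4 alkene of a (2S)-2-aryl-4-benzofuranyl-2,5-dihydrofuran-3-methanol; the transferred CH2 becomes C4 of the pyran.
- The dihydrofuran comes from a Suzuki coupling of an enol triflate with a benzofuran-2-boronate. The triflate comes from a Dieckmann closure of an O-alkylated (R)-β-hydroxy ester, whose carbinol centre (the later C2) is set by asymmetric transfer hydrogenation.
- Ring order: benzofuran furan ring (Sonogashira/cyclisation) and oxolane (Dieckmann) first, the temporary cyclopropane next, the dihydropyran last.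

Key step: step 14

Remark on the chemistry: the 2,3-trans isomer (aryl and C3 substituent both pseudo-equatorial) is assumed to be the thermodynamically favoured one; both phenols are carried as triisopropylsilyl ethers and the aryl ketone is left free, because the acceptor used for the ring opening is a formyl group that is later reduced selectively.

Abbreviations: TIPS = triisopropylsilyl; Ar = 3-methoxy-4-(TIPS-oxy)phenyl; Bf = 6-acetyl-5-(TIPS-oxy)-1-benzofuran-2-yl.

**Route**

Step 1
Reactants: 1 methyl vanillate; 2 chlorotriisopropylsilane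
Product: 3 methyl 3-methoxy-4-(TIPS-oxy)benzoate
Conditions: imidazole, DMF, rt
Reagents that add atoms: chlorotriisopropylsilane (2), CC(C)[Si](Cl)(C(C)C)C(C)C
Why: Imidazole-promoted silylation of the phenol (silyl ether formation) gives an ether that tolerates the later enolate, hydride and aqueous phosphate conditions and is removed by fluoride at the end.

Step 2
Reactants: 3 methyl 3-methoxy-4-(TIPS-oxy)benzoate; 4 tert-butyl acetate
Product: 5 tert-butyl 3-Ar-3-oxopropanoate
Conditions: LDA (3.2 equiv), 4 (3 equiv), THF, −78 → 0 °C; AcOH quench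
Reagents that add atoms: tert-butyl acetate (4), CC(=O)OC(C)(C)C
Why: Crossed Claisen condensation, in which the lithium enolate of tert-butyl acetate acylates on the non-enolisable benzoate and the β-keto ester is held as its enolate until the quench.

Step 3
Reactants: 5 tert-butyl 3-Ar-3-oxopropanoate
Product: 6 tert-butyl (3R)-3-Ar-3-hydroxypropanoate
Conditions: RuCl(p-cymene)[(R,R)-TsDPEN] (1 mol%), HCO2H–Et3N (5:2), DMF, 30 °C
Reagents that add atoms: none
Why: Noyori-type asymmetric transfer hydrogenation of an aryl ketone, in which the (R,R)-ligand should deliver hydride to the same face as in acetophenone reductions and so set the benzylic carbinol (the later C2) as R by catalyst control.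

Step 4
Reactants: 6 tert-butyl (3R)-3-Ar-3-hydroxypropanoate; 7 ethyl diazoacetate
Product: 8 tert-butyl (3R)-3-Ar-3-(2-ethoxy-2-oxoethoxy)propanoate
Conditions: Rh2(OAc)4 (1 mol%), CH2Cl2, rt, slow addition of 7
Reagents that add atoms: ethyl diazoacetate (7), CCOC(=O)C=[N+]=[N-]
Why: Rhodium-carbenoid O–H insertion alkylates the secondary alcohol under neutral conditions, so the β-hydroxy ester is neither dehydrated nor cleaved by retro-aldol reaction and the C–O bond at the stereocentre is not touched.

Step 5
Reactants: 8 tert-butyl (3R)-3-Ar-3-(2-ethoxy-2-oxoethoxy)propanoate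
Product: 9 tert-butyl (2R)-2-Ar-4-oxooxolane-3-carboxylate (C3 labile, keto/enol mixture)
Conditions: LiHMDS (2.2 equiv), THF, −78 → −30 °C; AcOH quench
Reagents that add atoms: none
Why: Dieckmann condensation under Curtin–Hammett control, in which the two ester enolates interconvert but only the tert-butyl ester enolate finds a reactive acceptor (the α-alkoxy ethyl ester, a tert-butyl ester being a poor acylating agent), and at low temperature it should cyclise faster than it expels the β-alkoxy group, so C2 stays intact while the new C3 centre is labile and of no consequence.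

Step 6
Reactants: 9 tert-butyl (2R)-2-Ar-4-oxooxolane-3-carboxylate; 10 trifluoromethanesulfonic anhydride
Product: 11 tert-butyl (2S)-2-Ar-4-(trifluoromethylsulfonyloxy)-2,5-dihydrofuran-3-carboxylate
Conditions: i-Pr2NEt, CH2Cl2, −78 °C
Reagents that add atoms: trifluoromethanesulfonic anhydride (10), O=S(=O)(OS(=O)(=O)C(F)(F)F)C(F)(F)F
Why: O-sulfonylation of the β-keto ester enol (enol triflate formation) can only involve the C3–C4 enol, which fixes the position of the alkene; the descriptor at C2 changes to S only because the priorities change.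

Step 7
Reactants: 11 tert-butyl (2S)-2-Ar-4-(trifluoromethylsulfonyloxy)-2,5-dihydrofuran-3-carboxylate
Product: 12 [(2S)-2-Ar-4-(trifluoromethylsulfonyloxy)-2,5-dihydrofuran-3-yl]methanol
Conditions: DIBAL-H (3 equiv), CH2Cl2, −78 → −30 °C; Rochelle salt work-up
Reagents that add atoms: none
Why: Ester reduction with DIBAL-H gives the allylic alcohol while the vinyl triflate is inert to the hydride at low temperature, so the hydride step is finished before the ketone-bearing benzofuran is introduced.

Step 8
Reactants: 13 2-bromo-1,4-dimethoxybenzene; 14 acetyl chloride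
Product: 15 1-(4-bromo-2,5-dimethoxyphenyl)ethanone
Conditions: AlCl3, CH2Cl2, 0 °C
Reagents that add atoms: acetyl chloride (14), CC(=O)Cl
Why: Friedel–Crafts acylation should go para to bromine and ortho to a methoxy group, the most activated unhindered position, which places bromine where C3a of the benzofuran will be; any demethylation next to the acetyl group is harmless.

Step 9
Reactants: 15 1-(4-bromo-2,5-dimethoxyphenyl)ethanone
Product: 16 1-(4-bromo-2,5-dihydroxyphenyl)ethanone
Conditions: BBr3 (3 equiv), CH2Cl2, −78 °C → rt; H2O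
Reagents that add atoms: none
Why: Lewis-acid cleavage of both aryl methyl ethers with BBr3 leaves the aryl bromide and the ketone untouched.

Step 10
Reactants: 16 1-(4-bromo-2,5-dihydroxyphenyl)ethanone; 17 ethynyltrimethylsilane
Product: 20 1-(5-hydroxy-1-benzofuran-6-yl)ethanone, via silylalkyne 18 (not isolated), via ethynylphenol 19 (not isolated)
Conditions: PdCl2(PPh3)2 (3 mol%), CuI (6 mol%), Et3N, DMF, 70 °C; then TBAF, 70 °C
Reagents that add atoms: ethynyltrimethylsilane (17), C#C[Si](C)(C)C
Why: Sonogashira coupling of the bromide activated by the para acetyl group, then fluoride desilylation and 5-endo-dig addition of the neighbouring phenol to the alkyne (benzofuran annulation), while the hydrogen-bonded phenol next to the acetyl group stays free.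

Step 11
Reactants: 20 1-(5-hydroxy-1-benzofuran-6-yl)ethanone; 2 chlorotriisopropylsilane
Product: 21 1-[5-(TIPS-oxy)-1-benzofuran-6-yl]ethanone
Conditions: NaH (1.05 equiv), THF, 0 °C; then 2, rt
Reagents that add atoms: chlorotriisopropylsilane (2), CC(C)[Si](Cl)(C(C)C)C(C)C
Why: One equivalent of NaH deprotonates only the phenol, and silylation of the phenoxide protects it for the carbenoid, oxidation and acylation steps.

Step 12
Reactants: 21 1-[5-(TIPS-oxy)-1-benzofuran-6-yl]ethanone; 22 bis(pinacolato)diboron
Product: 23 1-[2-(4,4,5,5-tetramethyl-1,3,2-dioxaborolan-2-yl)-5-(TIPS-oxy)-1-benzofuran-6-yl]ethanone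
Conditions: [Ir(OMe)(cod)]2 (1.5 mol%), 4,4'-di-tert-butyl-2,2'-bipyridine (3 mol%), THF, 50 °C
Reagents that add atoms: bis(pinacolato)diboron (22), CC1(C)OB(OC1(C)C)B1OC(C)(C)C(C)(C)O1
Why: Iridium-catalysed C–H borylation (Miyaura–Hartwig type) should go to the most acidic unhindered heteroaryl C–H at C2, the benzene-ring positions being blocked by ortho substituents.

Step 13
Reactants: 12 [(2S)-2-Ar-4-(trifluoromethylsulfonyloxy)-2,5-dihydrofuran-3-yl]methanol; 23 the benzofuran-2-boronate
Product: 24 [(2S)-2-Ar-4-Bf-2,5-dihydrofuran-3-yl]methanol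
Conditions: PdCl2(dppf) (5 mol%), K3PO4, THF–H2O (10:1), 45 °C
Reagents that add atoms: none
Why: Suzuki–Miyaura coupling of the enol triflate with the heteroaryl boronate at mild temperature tolerates the free alcohol, the ketone and the silyl ethers and does not involve C2.

Step 14
Reactants: 24 [(2S)-2-Ar-4-Bf-2,5-dihydrofuran-3-yl]methanol; 25 diiodomethane
Product: 26 [(1R,2S,5R)-2-Ar-5-Bf-3-oxabicyclo[3.1.0]hexan-1-yl]methanol (cyclopropane CH2 anti to Ar)
Conditions: Et2Zn (4 equiv), CH2I2 (8 equiv), CH2Cl2, −10 °C → rt; aq. NaHCO3 quench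
Reagents that add atoms: diiodomethane (25), ICI
Why: Et2Zn converts the carbinol into its zinc alkoxide and, with CH2I2, into an iodomethylzinc carbenoid that is held by the alkoxide and transfers CH2 to the neighbouring C3=C4 alkene in one concerted butterfly-type [2+1] step, forming both new C–C bonds (the later C3–C4 and C4–C5 of the pyran) at once. The closest known reaction type is the hydroxyl-directed Simmons–Smith cyclopropanation in the Furukawa modification, which is established for tetrasubstituted allylic alcohols. The only ring closed is the cyclopropane, by concerted syn addition across the alkene (a cheletropic [2+1] closure), which gives the cis-fused 3-oxabicyclo[3.1.0]hexane; no ring of the target is closed here. The two new quaternary stereocentres arise together, cis fusion is enforced by the ring, and the methylene should enter anti to the C2 aryl group by substrate control; both centres are erased in step 16. The step needs chemoselectivity for this alkene over the benzofuran C2=C3 bond, the arenes and the ketone, which is secured by delivery from the allylic alkoxide, by the electron-rich styrene-type alkene and by the aromaticity of the benzofuran, and C2 is not involved.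

Step 15
Reactants: 26 [(1R,2S,5R)-2-Ar-5-Bf-3-oxabicyclo[3.1.0]hexan-1-yl]methanol
Product: 27 (1S,2S,5R)-2-Ar-5-Bf-3-oxabicyclo[3.1.0]hexane-1-carbaldehyde
Conditions: Dess–Martin periodinane, pyridine, CH2Cl2, 0 °C → rt
Reagents that add atoms: none
Why: Dess–Martin oxidation of the primary carbinol under buffered conditions should give the aldehyde without opening the cyclopropane.

Step 16
Reactants: 27 (1S,2S,5R)-2-Ar-5-Bf-3-oxabicyclo[3.1.0]hexane-1-carbaldehyde
Product: 28 (2R)-2-Ar-5-Bf-3,4-dihydro-2H-pyran-3-carbaldehyde, mixture of C3 epimers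
Conditions: Sc(OTf)3 (10 mol%), 4 Å MS, CH2Cl2, 0 °C → rt
Reagents that add atoms: none
Why: Proposed new method: Sc(OTf)3 on the formyl oxygen should polarise the donor–acceptor bond C1–C5 of the cyclopropane, heterolysis gives a C5 cation stabilised by the benzofuran-2-yl group and a scandium enolate at C1, and loss of a proton from the neighbouring OCH2 group (its C–H bonds are the better hyperconjugative donors and the enol ether formed is conjugated with the benzofuran) followed by C-protonation of the enolate gives the six-membered ring by cleavage of the zero-atom bridge; closure of the enolate oxygen onto C5 (the Cloke–Wilson pathway) would need a bridgehead alkene and is not available; the closest known reaction type is the Lewis-acid ring-opening isomerisation of donor–acceptor cyclopropanes to alkenes; C3 forms without control here and the two cyclopropane stereocentres disappear, the descriptor at C2 changing to R only through the priorities.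

Step 17
Reactants: 28 (2R)-2-Ar-5-Bf-3,4-dihydro-2H-pyran-3-carbaldehyde, mixture of C3 epimers
Product: 29 (2R,3R)-2-Ar-5-Bf-3,4-dihydro-2H-pyran-3-carbaldehyde (2,3-trans)
Conditions: DBU (0.2 equiv), CH2Cl2, 0 °C
Reagents that add atoms: none
Why: Base-mediated epimerisation of the aldehyde α-centre through its enolate (thermodynamic control) should favour the trans isomer with aryl and formyl groups both pseudo-equatorial, which sets C3, and the catalytic amidine at low temperature limits β-elimination of the ring oxygen.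

Step 18
Reactants: 29 (2R,3R)-2-Ar-5-Bf-3,4-dihydro-2H-pyran-3-carbaldehyde
Product: 30 [(2R,3S)-2-Ar-5-Bf-3,4-dihydro-2H-pyran-3-yl]methanol (2,3-trans)
Conditions: NaBH4, EtOH–CH2Cl2 (3:7), −78 °C
Reagents that add atoms: none
Why: Chemoselective borohydride reduction, since at −78 °C the aldehyde should be reduced much faster than the conjugated, ortho-substituted aryl ketone.

Step 19
Reactants: 30 [(2R,3S)-2-Ar-5-Bf-3,4-dihydro-2H-pyran-3-yl]methanol; 31 acetic anhydride
Product: 32 [(2R,3S)-2-Ar-5-Bf-3,4-dihydro-2H-pyran-3-yl]methyl acetate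
Conditions: pyridine, DMAP (cat.), CH2Cl2, 0 °C
Reagents that add atoms: acetic anhydride (31), CC(=O)OC(C)=O
Why: Nucleophile-catalysed acetylation (esterification) of the only free hydroxyl group.

Step 20
Reactants: 32 [(2R,3S)-2-Ar-5-Bf-3,4-dihydro-2H-pyran-3-yl]methyl acetate
Product: 33 propolis-benzofuran A
Conditions: TBAF (2.4 equiv), AcOH (2.4 equiv), THF, 0 °C
Reagents that add atoms: none
Why: Fluoride cleaves both aryl silyl ethers (desilylation) and the acetic acid buffer keeps the phenoxides protonated, so the primary acetate and the enol ether should survive.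

**Compound list**

1 | methyl vanillate (methyl 4-hydroxy-3-methoxybenzoate) | COC(=O)c1ccc(O)c(OC)c1 | starting material
2 | chlorotriisopropylsilane | CC(C)[Si](Cl)(C(C)C)C(C)C | starting material
3 | methyl 3-methoxy-4-(triisopropylsilyloxy)benzoate | COC(=O)c1ccc(O[Si](C(C)C)(C(C)C)C(C)C)c(OC)c1 | intermediate
4 | tert-butyl acetate | CC(=O)OC(C)(C)C | starting material
5 | tert-butyl 3-[3-methoxy-4-(triisopropylsilyloxy)phenyl]-3-oxopropanoate | COc1cc(C(=O)CC(=O)OC(C)(C)C)ccc1O[Si](C(C)C)(C(C)C)C(C)C | intermediate
6 | tert-butyl (3R)-3-hydroxy-3-[3-methoxy-4-(triisopropylsilyloxy)phenyl]propanoate | COc1cc([C@H](O)CC(=O)OC(C)(C)C)ccc1O[Si](C(C)C)(C(C)C)C(C)C | intermediate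
7 | ethyl diazoacetate | CCOC(=O)C=[N+]=[N-] | starting material
8 | tert-butyl (3R)-3-(2-ethoxy-2-oxoethoxy)-3-[3-methoxy-4-(triisopropylsilyloxy)phenyl]propanoate | COc1cc([C@H](OCC(=O)OCC)CC(=O)OC(C)(C)C)ccc1O[Si](C(C)C)(C(C)C)C(C)C | intermediate
9 | tert-butyl (2R)-2-[3-methoxy-4-(triisopropylsilyloxy)phenyl]-4-oxooxolane-3-carboxylate (C3 labile) | COc1cc([C@@H]2OCC(=O)C2C(=O)OC(C)(C)C)ccc1O[Si](C(C)C)(C(C)C)C(C)C | intermediate
10 | trifluoromethanesulfonic anhydride | O=S(=O)(OS(=O)(=O)C(F)(F)F)C(F)(F)F | starting material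
11 | tert-butyl (2S)-2-[3-methoxy-4-(triisopropylsilyloxy)phenyl]-4-(trifluoromethylsulfonyloxy)-2,5-dihydrofuran-3-carboxylate | COc1cc([C@@H]2OCC(OS(=O)(=O)C(F)(F)F)=C2C(=O)OC(C)(C)C)ccc1O[Si](C(C)C)(C(C)C)C(C)C | intermediate
12 | [(2S)-2-[3-methoxy-4-(triisopropylsilyloxy)phenyl]-4-(trifluoromethylsulfonyloxy)-2,5-dihydrofuran-3-yl]methanol | COc1cc([C@@H]2OCC(OS(=O)(=O)C(F)(F)F)=C2CO)ccc1O[Si](C(C)C)(C(C)C)C(C)C | intermediate
13 | 2-bromo-1,4-dimethoxybenzene | COc1ccc(OC)c(Br)c1 | starting material
14 | acetyl chloride | CC(=O)Cl | starting material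
15 | 1-(4-bromo-2,5-dimethoxyphenyl)ethanone | CC(=O)c1cc(OC)c(Br)cc1OC | intermediate
16 | 1-(4-bromo-2,5-dihydroxyphenyl)ethanone | CC(=O)c1cc(O)c(Br)cc1O | intermediate
17 | ethynyltrimethylsilane | C#C[Si](C)(C)C | starting material
18 | 1-{2,5-dihydroxy-4-[(trimethylsilyl)ethynyl]phenyl}ethanone | CC(=O)c1cc(O)c(C#C[Si](C)(C)C)cc1O | intermediate
19 | 1-(4-ethynyl-2,5-dihydroxyphenyl)ethanone | CC(=O)c1cc(O)c(C#C)cc1O | intermediate
20 | 1-(5-hydroxy-1-benzofuran-6-yl)ethanone | CC(=O)c1cc2occc2cc1O | intermediate
21 | 1-[5-(triisopropylsilyloxy)-1-benzofuran-6-yl]ethanone | CC(=O)c1cc2occc2cc1O[Si](C(C)C)(C(C)C)C(C)C | intermediate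
22 | bis(pinacolato)diboron | CC1(C)OB(OC1(C)C)B1OC(C)(C)C(C)(C)O1 | starting material
23 | 1-[2-(4,4,5,5-tetramethyl-1,3,2-dioxaborolan-2-yl)-5-(triisopropylsilyloxy)-1-benzofuran-6-yl]ethanone | CC(=O)c1cc2oc(B3OC(C)(C)C(C)(C)O3)cc2cc1O[Si](C(C)C)(C(C)C)C(C)C | intermediate
24 | [(2S)-4-[6-acetyl-5-(triisopropylsilyloxy)-1-benzofuran-2-yl]-2-[3-methoxy-4-(triisopropylsilyloxy)phenyl]-2,5-dihydrofuran-3-yl]methanol | COc1cc([C@@H]2OCC(c3cc4cc(O[Si](C(C)C)(C(C)C)C(C)C)c(C(C)=O)cc4o3)=C2CO)ccc1O[Si](C(C)C)(C(C)C)C(C)C | intermediate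
25 | diiodomethane | ICI | starting material
26 | [(1R,2S,5R)-5-[6-acetyl-5-(triisopropylsilyloxy)-1-benzofuran-2-yl]-2-[3-methoxy-4-(triisopropylsilyloxy)phenyl]-3-oxabicyclo[3.1.0]hexan-1-yl]methanol | COc1cc([C@@H]2OC[C@@]3(c4cc5cc(O[Si](C(C)C)(C(C)C)C(C)C)c(C(C)=O)cc5o4)C[C@@]23CO)ccc1O[Si](C(C)C)(C(C)C)C(C)C | intermediate
27 | (1S,2S,5R)-5-[6-acetyl-5-(triisopropylsilyloxy)-1-benzofuran-2-yl]-2-[3-methoxy-4-(triisopropylsilyloxy)phenyl]-3-oxabicyclo[3.1.0]hexane-1-carbaldehyde | COc1cc([C@@H]2OC[C@@]3(c4cc5cc(O[Si](C(C)C)(C(C)C)C(C)C)c(C(C)=O)cc5o4)C[C@@]23C=O)ccc1O[Si](C(C)C)(C(C)C)C(C)C | intermediate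
28 | (2R)-5-[6-acetyl-5-(triisopropylsilyloxy)-1-benzofuran-2-yl]-2-[3-methoxy-4-(triisopropylsilyloxy)phenyl]-3,4-dihydro-2H-pyran-3-carbaldehyde, mixture of C3 epimers | COc1cc([C@@H]2OC=C(c3cc4cc(O[Si](C(C)C)(C(C)C)C(C)C)c(C(C)=O)cc4o3)CC2C=O)ccc1O[Si](C(C)C)(C(C)C)C(C)C | intermediate
29 | (2R,3R)-5-[6-acetyl-5-(triisopropylsilyloxy)-1-benzofuran-2-yl]-2-[3-methoxy-4-(triisopropylsilyloxy)phenyl]-3,4-dihydro-2H-pyran-3-carbaldehyde (2,3-trans) | COc1cc([C@@H]2OC=C(c3cc4cc(O[Si](C(C)C)(C(C)C)C(C)C)c(C(C)=O)cc4o3)C[C@H]2C=O)ccc1O[Si](C(C)C)(C(C)C)C(C)C | intermediate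
30 | [(2R,3S)-5-[6-acetyl-5-(triisopropylsilyloxy)-1-benzofuran-2-yl]-2-[3-methoxy-4-(triisopropylsilyloxy)phenyl]-3,4-dihydro-2H-pyran-3-yl]methanol (2,3-trans) | COc1cc([C@@H]2OC=C(c3cc4cc(O[Si](C(C)C)(C(C)C)C(C)C)c(C(C)=O)cc4o3)C[C@H]2CO)ccc1O[Si](C(C)C)(C(C)C)C(C)C | intermediate
31 | acetic anhydride | CC(=O)OC(C)=O | starting material
32 | [(2R,3S)-5-[6-acetyl-5-(triisopropylsilyloxy)-1-benzofuran-2-yl]-2-[3-methoxy-4-(triisopropylsilyloxy)phenyl]-3,4-dihydro-2H-pyran-3-yl]methyl acetate | COc1cc([C@@H]2OC=C(c3cc4cc(O[Si](C(C)C)(C(C)C)C(C)C)c(C(C)=O)cc4o3)C[C@H]2COC(C)=O)ccc1O[Si](C(C)C)(C(C)C)C(C)C | intermediate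
33 | propolis-benzofuran A, [(2R,3S)-5-(6-acetyl-5-hydroxy-1-benzofuran-2-yl)-2-(4-hydroxy-3-methoxyphenyl)-3,4-dihydro-2H-pyran-3-yl]methyl acetate | COc1cc([C@@H]2OC=C(c3cc4cc(O)c(C(C)=O)cc4o3)C[C@H]2COC(C)=O)ccc1O | target

**Step count and risks**

Total step count: 20. Longest linear sequence: 15 steps (steps 1–7 and 13–20); the benzofuran boronate (steps 8–12) is a five-step branch.

Steps most likely to fail:

1. Step 16 (fragmentation of the donor–acceptor cyclopropane). After the ring cleavage the proton may be lost from C4 instead of C6, which leads towards a conjugated enal, or the Lewis acid may ionise the benzylic C2–O bond with loss of configuration at C2. The fallback uses known chemistry, sets out from 27 and comes back to the route at 28. MgI2 in Et2O–CH2Cl2 at 0 °C should open the activated cyclopropane by homoconjugate addition of iodide at the donor carbon, as known for cyclopropyl ketones and spirocyclopropyl oxindoles. Aqueous work-up then gives the γ-iodo aldehyde (2R)-5-Bf-5-iodo-2-Ar-oxane-3-carbaldehyde F1. DBU in toluene at 0 °C should remove hydrogen iodide by anti elimination, taking the more acidic C6–H next to the ring oxygen, and give 28, which continues with step 17.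

2. Step 17 (equilibration at C3). The aldehyde enolate may expel the ring oxygen by β-elimination (retro-oxa-Michael opening), which would erode C2 or destroy the pyran, or the equilibrium may not favour the trans isomer enough.

3. Step 14 (key step). Methylene transfer to the hindered, conjugated tetrasubstituted alkene may be slow, and zinc iodide may meanwhile ionise the doubly activated C2–O bond of the dihydrofuran or the product carbinol. The fallback reverses the polarity of the cyclopropanation while keeping the same two bonds; it sets out from 24 and comes back at 27. MnO2 in CH2Cl2 at rt should oxidise the allylic alcohol to the enal (2S)-2-Ar-4-Bf-2,5-dihydrofuran-3-carbaldehyde F2. Dimethylsulfoxonium methylide (Me3S(O)I, NaH, DMSO, rt) should then add in conjugate fashion to C4, and the enolate closes the three-membered ring at C3 (Corey–Chaykovsky cyclopropanation), again anti to the aryl group, which gives 27 directly.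

Further compounds
F1 | step 16 | (2R)-5-[6-acetyl-5-(triisopropylsilyloxy)-1-benzofuran-2-yl]-5-iodo-2-[3-methoxy-4-(triisopropylsilyloxy)phenyl]oxane-3-carbaldehyde (C3 and C5 epimers) | COc1cc([C@@H]2OCC(I)(c3cc4cc(O[Si](C(C)C)(C(C)C)C(C)C)c(C(C)=O)cc4o3)CC2C=O)ccc1O[Si](C(C)C)(C(C)C)C(C)C
F2 | step 14 | (2S)-4-[6-acetyl-5-(triisopropylsilyloxy)-1-benzofuran-2-yl]-2-[3-methoxy-4-(triisopropylsilyloxy)phenyl]-2,5-dihydrofuran-3-carbaldehyde | COc1cc([C@@H]2OCC(c3cc4cc(O[Si](C(C)C)(C(C)C)C(C)C)c(C(C)=O)cc4o3)=C2C=O)ccc1O[Si](C(C)C)(C(C)C)C(C)C
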